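An easy step first: eta carries twice the Xi of gamma, and Ym reaches about the same level in eta at 2.00 h (48 %) as in gamma at 4.00 h (52 %), so you can treat Ym as a roughly pseudo-first-order decay whose time constant shrinks as more Xi is charged.

in all of them: Ym 0.20 M

| run | Gy | Xi | remark | time |
|---|---|---|---|---|
| gamma | 0.10 M | 0.16 mM | run made earlier |  |
| eta | 0.10 M | 0.34 mM | run made earlier |  |
| midnight | 0.100 M | 0.20 mM |  | 8.0 h |
| summer | 0.100 M | 0.40 mM |  | 8.0 h |

- gamma (time / h: Qa / %, Ym / %): 0.417: 9, 86; 1.00: 15, 81; 2.00: 19, 67; 3.00: 28, 58; 4.00: 26, 52; 6.00: 32, 42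
- eta (time / h: Qa / %, Ym / %): 0.417: 16, 85; 1.00: 26, 67; 2.00: 35, 48; 3.00: 40, 37; 4.00: 41, 31; 6.00: 36, 18

(readings scatter by 2 percentage points)

- the earlier runs were read with a standard deviation of 2 percentage points

- which of the two there is more of at the end, midnight (Xo / Qa)
- which of the two there is more of at the end, summer (Xo / Qa)
- final Qa, as a percentage of the Ym charged, in midnight
- final Qa, as a percentage of the Ym charged, in summer

Scale a flask's time t by its Xi charge over eta's, τ = t·[Xi]/[Xi]eta, which for midnight gives

τ = 4.71 h

and this eta-equivalent time, the hours eta needs to match a flask's Xi charge multiplied by its time, is what I carry. Reading between eta's values at 4.00 h and 6.00 h, you get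

Ym ≈ 26.4 %, Qa ≈ 39.2 %

But a loss of Ym that runs on real hours would ignore this clock, so test it on gamma's last reading, where τ = 2.82 h: eta there has Qa near 39.1 %, gamma read 32 %, a shortfall of 7.1 points. Midnight has about the same surplus of real hours, 3.29 h against 3.18 h, and if I suppose that loss follows Ym, I scale the shortfall by midnight's Ym over gamma's 42 %:

Qa, midnight ≈ 34.8 %

Is Xo ahead in midnight? Gamma's reading at 1.00 h leaves 21.1 % of the lost Ym unaccounted for, and if I take that as the share going aside, then

Xo, midnight ≈ 23.3 %

which is less than Qa.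

Summer's τ = 9.41 h lies beyond eta's last reading, so I continue eta's late fall of Qa, 0.0650 h⁻¹:

Qa, summer ≈ 28.8 %, Xo, summer ≈ 35.9 %

with Ym counted at eta's last reading. That rate rests on two readings with a scatter of 2 points, so the Qa figure is soft, and the margin of 7.1 points for Xo in summer is no safe one: Xo here is a balance less Qa, so 3.5 points more Qa closes it, and Xo in summer stands as a weak lean.

The forecast gave 28 % for midnight and 26 % for summer, “with Xo the larger in both”.

    Ym + Xi → Xi + Qa (k = 20.0 L mol⁻¹ min⁻¹)
    Xi + Qa → Xi + Xo (k = 13.0 L mol⁻¹ min⁻¹)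
    Ym + Gy → Gu (k = 0.0100 L mol⁻¹ min⁻¹)
    Xi ⇌ Ji (K = 1.20, k = 0.00850 min⁻¹)

Midnight ends with 37.7 % Qa against 17.7 % Xo, and summer with 33.4 % against 44.0 %. At 2.05 h midnight made Qa 3.97 times faster than it used it up, each step taken net, and at 8.00 h, which is 4.71 h on eta's clock, that figure is 1.04, so Qa in midnight is barely climbing. A neighbour of midnight charged with 8.0 × 10⁻⁵ M of Xi reaches 1.88 h on the same clock, close to eta's reading at 2.00 h, and it ends with Ym 47.5 % against eta's 48 %, but with Qa 24.7 % against eta's 35 %.

The data are simulated with constants of no real substance, noise included.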